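The readings were computed on assumed constants, noise included.

Open a ledger on the substrates. They are the limiting reagent, and the solid reagent, which feeds partner into solution, stands at 2.50 equiv per left-handed substrate.

- amber: left-handed substrate 0.75 M; right-handed substrate 0.75 M; solid reagent 2.5 equiv; run made earlier
- flask: left-handed substrate 0.50 M; solid reagent 2.50 equiv; right-handed substrate 0.50 M; time 2.0 h

amber run (percent of the left-handed substrate and right-handed substrate together charged)

| time / min | left-handed product / % | right-handed substrate / % |
|---|---|---|
| 3.00 | 0 | 46.5 |
| 8.00 | 1.6 | 41.7 |
| 15.0 | 1.2 | 37.5 |
| 25.0 | 3.0 | 33.7 |

(readings scatter by 0.5 percentage points)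

- partner is single-handed; left-handed substrate and right-handed substrate are mirror images of each other, charged as a racemate, each of them at the stated concentration
- as a solid, counted per litre of solution: solid reagent
- what was read earlier has a scatter of 0.5 percentage points, one standard deviation
- at the start none of the solid reagent is in solution
- the handed part of partner does not stay in what it makes, so the products of the two hands are mirror images too

- the left-handed product in the flask at 2.0 h, as a percentage of the left-handed substrate and right-handed substrate together charged
- the right-handed substrate in the flask at 2.0 h, as a percentage of the left-handed substrate and right-handed substrate together charged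
- concentration of partner at 2.0 h, in M

Each hand starts at half of the charge. The amber run reads the right-handed substrate, which falls from 41.7% at 8.00 min to 33.7% at 25.0 min. That gives 0.0125 /min. Call this the drain constant, the pseudo-first-order fraction of right-handed substrate lost per minute after the opening minutes. It is a reading, with a scatter of 0.5 percentage points on each end, and it means a half-life of 55.3 min. The opening pace was 0.0242 /min, about twice the drain, so you leave that quick slip out.

You assume the solid holds [partner] at saturation. A first-order constant then carries no concentration, and you take it unchanged to the flask at 0.50 M.

Now book the flask at 2.0 h. Right-handed substrate, run on from the amber reading, books at 10.2%. You book the left-handed substrate the same. Left-handed product, at the amber reading of 0.184 per unit of right-handed substrate lost, books at 7.32%. The closing entry, 72.3%, goes to what the amber run does not read.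

The forecast gave 3.8% left-handed product, 29% right-handed substrate and [partner] 0.015 M, and said: “This is a tentative reading, because the solid might replenish partner.”

The flask gives 9.35% left-handed product, 10.8% right-handed substrate and [partner] 0.168 M, against your 7.32% and 10.2%.

    achiral form → side product (k = 3.70 × 10⁻⁴ /s)
    achiral form → waste (k = 6.30 × 10⁻⁴ /s)
    solid reagent ⇌ partner, rate k3*(cs3 - [partner]) while solid is left; crystals form when [partner] > cs3 (solubility = 0.170 M, k = 0.00480 /s)
    partner + right-handed substrate → right-handed product (k = 1.70 × 10⁻⁴ /M/s)
    left-handed substrate ⇌ achiral form (K = 0.580, k = 5.00 × 10⁻⁴ /s)
    right-handed substrate ⇌ achiral form (K = 0.580, k = 5.00 × 10⁻⁴ /s)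
    partner + left-handed substrate → left-handed product (k = 3.60 × 10⁻⁴ /M/s)

Dissolution has half of its turnover behind it by 0.121 h, earlier than the loss of achiral form to waste, at 0.741 h. [partner] stands at 0.158 M after 0.200 h and 0.168 M at 2.0 h, under a saturation of 0.17 M. Run the drain on from the flask's 10.8%: reaching 8.0 h takes 6.51 half-lives and leaves 0.120%. The same flask read at 8.0 h holds 0.138% right-handed substrate.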